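# Proposed synthesis of [(1S,2S,5S,6S)-2,5-bis(benzoyloxy)-1,6-dihydroxycyclohex-3-en-1-yl]methyl benzoate (19)

## Analysis of the target

Compound 19 is a cyclohex-3-ene in which every sp3 ring carbon is oxygenated. C1 is a quaternary carbinol that also carries the exocyclic C7H2OBz group, C2 and C5 are allylic benzoates on either side of C3=C4, and C6 is a free secondary alcohol. These atom numbers are used throughout, and the β face is defined as the face that carries C1–O. The four stereocentres are (1S,2S,5S,6S): C1–OH, C6–OH and C5–OBz lie on the β face, C2–OBz and C7 on the α face, so C1–O/C6–O and C5–O/C6–O are cis and C1–O/C2–O is trans. The functional groups are fragile as a set: three benzoates sit next to two free hydroxyls, so base can move acyl groups from O5 to O6 or from O2 and O7 to O1, and the 2,5-diacyloxy-3-ene is only eliminations away from an arene. The difficulty is therefore not the carbon skeleton, which is that of a C7 arene, but placing five oxygens with the right relative and absolute configuration and acylating exactly three of them. The feature the plan rests on is that C1, with its hydroxyl and C7 arm, is the sp3 carbon of a latent para-quinol: with C4 as a carbonyl, C2=C3 and C6=C5 are the two enone arms of a cyclohexa-2,5-dienone with a mirror plane through C1, C4 and C7. Because C1–O and C6–O are cis, one acetal carbon can bridge them, so an oxygen tethered to O1 can be delivered to C6 of one arm; the choice of arm fixes C1 and C6 together, and the surviving enone provides the handles for C5 (enolisation) and for C2 and C3=C4 (epoxidation and reductive transposition).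

## Retrosynthetic reasoning

**19 to 18.** The last forward step cleaves the two C–O bonds at the acetal carbon and releases 5. The cyclohexylmethylidene acetal is the only protecting group for O1 and O6. It keeps both out of every acylation, so no selective benzoylation among five hydroxyls is ever needed, and it holds the cis-fused bicycle whose shape directs the earlier steps. The forward step is an acid hydrolysis that leaves allylic benzoates alone.

**18 to 17 and 2.** The C5–O bond is formed with inversion. Reagents reach the bicycle from the α face, so the C5 oxygen first arrives on the wrong face. A Mitsunobu displacement by the carboxylate of 2 corrects the configuration and installs the last ester in one operation. It is placed late because a benzoate at C5 next to the C4 ketone would be exposed to the basic epoxidation and to the nucleophilic conditions of the reductive transposition. At the stage of 17 the carbinol is a plain secondary allylic alcohol.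

**17 to 16 to 14 and 15.** These are functional-group changes only: the silyl ether on O5 is removed and O2 is acylated with 15 while O5 is still masked.

**14 to 11 to 10.** The C2–O bond and the C3=C4 double bond are traced back to the enone C2=C3–C4=O. A Wharton transposition, running through 12 and 13, leads back to the epoxy ketone 11, and this to the enone 10 by nucleophilic epoxidation. The untouched enone arm has C2, C3 and C4 in exactly the oxidation pattern needed: the epoxide brings oxygen to C2 anti to C1–O, and the transposition keeps that bond while removing the C4 oxygen.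

**10 to 8 to 7.** The C5–O bond is cut by a retro-Rubottom oxidation. C1 is quaternary, so the enone 7 can enolise only towards C5. The silyl group of the enol ether 8 migrates to O5 during the oxidation, through 9, and then serves as the O5 protecting group at no cost in steps.

**7 to 4 and 5.** This is the central disconnection: the C6–O bond and the O1–C(acetal) bond are cut, returning the achiral para-quinol 4 and aldehyde 5. No skeletal bond has to be made, the dioxolane can only be cis-fused, and the forward reaction has one task, to tell the two enantiotopic enone arms apart.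

**4 to 3 to 1 and 2.** The C1–O bond comes from oxidative dearomatisation of phenol 3 in an aqueous medium that supplies the oxygen nucleophile, and the ester from 1 and 2. The C7 benzoate is in place from the first step, so O7 never needs to be differentiated later.

## Alternatives that were turned down

**Alternative 1:** The ring bond C1–C2 is disconnected by a retro-Ireland–Claisen rearrangement. The substrate is a δ-lactone built from D-galactose A2 that carries an (E)-2-alkoxyvinyl group on its carbinol carbon. In the forward sense its silyl ketene acetal rearranges: the C1–C2 bond forms, the ring O–C4 bond breaks, C3=C4 appears, and the cyclohexene acid A1 results, with C1–OMOM, C2–OPMB and a C5/C6 acetonide.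

- For it: C5 and C6 come from D-galactose A2 with their cis relationship already present. The cyclic transition state transfers this chirality to C1 and C2, the quaternary centre and the carbocycle form together, and the double bond appears in the right place. On absolute configuration it is stronger than the chosen route, since no enantioselective catalyst is needed.
- Against it: A1 is far from 19. The carboxyl group must be reduced to C7H2OH, three different protecting groups must be exchanged for the benzoate pattern, and the C5/C6 diol set free from the acetonide must be benzoylated at O5 only, a differentiation for which the structure offers little handle. The lactone enolate has a β-alkoxy group that can be eliminated, and the enol ether needs a defined E geometry that a Wittig-type construction does not guarantee.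
- Comparison: the chosen route offers in exchange a carbocycle that is present from the start, O5 and O6 introduced separately and therefore already differentiated, and about half the step count.

**Alternative 2:** The C2–C3 bond is disconnected. A chain built from L-ribose A4, branched to create the quaternary C1 with its C7 benzoate, carries a (Z)-vinyl iodide at C3 and an aldehyde at C2. CrCl2 with catalytic NiCl2 closes the ring by a Nozaki–Hiyama–Kishi reaction to the cyclohexenol A3.

- For it: A3 is only a benzoylation and an acetonide hydrolysis away from 19, an endgame as short as that from 17 in the chosen route. C1, C5 and C6 come from the chiral pool, and the O5 and O7 benzoates are already in place.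
- Against it: the C2 carbinol centre is created in the ring closure itself. Its configuration, trans to C1–O, depends on the facial preference of an α-alkoxy aldehyde on a quaternary carbon, which chelation and dipole models predict in opposite senses. The precursor requires L-ribose A4 to be converted into a branched unnatural sugar, a Z-selective iodo-olefination and an aldehyde next to a quaternary centre, all in the presence of benzoates, and the closure uses a large excess of a toxic divalent chromium salt.
- Comparison: the chosen route sets C2 by attack on a rigid bicycle and reaches its key substrate in two steps. Its price is that the absolute configuration rests on a catalyst rather than on a sugar.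

**Alternative 3:** The bonds C1–C2 and C5–C6 are disconnected by a Diels–Alder reaction between furan A6 and 2-bromoacrolein A7. A chiral oxazaborolidinone Lewis acid derived from an N-sulfonyl amino acid would give the 7-oxabicyclo[2.2.1]heptene aldehyde A5.

- For it: two ring bonds and the quaternary carbon are made in one catalytic step from the simplest possible components. On skeletal construction and on precedent for enantiocontrol it is at least as strong as the chosen key step. The aldehyde maps onto C7 and the bromide is a handle for C1–O.
- Against it: the oxygen bridge ties O2 and O5 to the same face, whereas 19 has them trans, so one of the two must be inverted during bridge opening, with regiochemistry that is difficult to secure. C6 arrives as a methylene and needs a stereoselective hydroxylation, the tertiary bromide must become a tertiary alcohol of defined configuration, and on heating A5 can revert to furan A6 and 2-bromoacrolein A7.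
- Comparison: in the chosen route C2–O and C5–O are introduced independently on a substrate that already has C1–O and C6–O, and the many redox and substitution steps after the cycloaddition are avoided.

Key step: step 3

Assumption: one enantiomer of the phosphoric acid is taken to select the C6=C5 arm and give the (1S,6S) product; that enantiomer is assigned by a test reaction, and nothing else in the route changes with the choice.

## Route

Step 1
Reactants: 1 4-hydroxybenzyl alcohol; 2 benzoic acid
Product: 3 4-hydroxybenzyl benzoate
Conditions: PPh3, DIAD, THF, 0 °C to rt
Reagents that add atoms: benzoic acid, O=C(O)c1ccccc1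
Why: Mitsunobu esterification; the carboxylic acid (pKa about 4), not the phenol (pKa about 10), protonates the betaine and supplies the nucleophile, so the benzylic carbon is esterified and the phenol stays free. No phenoxide is formed, which avoids loss of benzoate to a quinone methide.

Step 2
Reactants: 3 4-hydroxybenzyl benzoate
Product: 4 (1-hydroxy-4-oxocyclohexa-2,5-dien-1-yl)methyl benzoate
Conditions: PhI(OAc)2, MeCN/H2O (3:1), 0 °C
Reagents that add atoms: water, O
Why: Oxidative dearomatisation of a para-substituted phenol with a hypervalent iodine reagent; the aryloxy iodane ionises and water adds at the para carbon C1 to give the para-quinol. The medium is weakly acidic, which the benzylic ester tolerates.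

Step 3
Reactants: 4 (1-hydroxy-4-oxocyclohexa-2,5-dien-1-yl)methyl benzoate; 5 cyclohexanecarbaldehyde
Product: 7 [(1S,6S)-1,6-[(R)-cyclohexylmethylidenedioxy]-4-oxocyclohex-2-en-1-yl]methyl benzoate, via hemiacetal 6 (not isolated)
Conditions: 3,3'-bis(2,4,6-triisopropylphenyl)-1,1'-binaphthyl-2,2'-diyl hydrogen phosphate (10 mol %, the enantiomer that delivers (1S,6S)-7), 5 (3 equiv), ClCH2CH2Cl, rt
Reagents that add atoms: cyclohexanecarbaldehyde, O=CC1CCCCC1
Why: The phosphoric acid catalyses reversible addition of the tertiary C1 hydroxyl of 4 to the aldehyde, giving hemiacetal 6 as two rapidly interconverting enantiomers. In the hydrogen-bonded complex the P–OH group activates the dienone carbonyl and the P=O oxygen holds the hemiacetal hydroxyl, which adds to C6 of one enone arm; tautomerisation of the dienol then gives 7. The closest known reaction type is the chiral phosphoric acid-catalysed acetalisation/oxa-Michael desymmetrisation of para-quinols with aldehydes to cis-fused 1,3-dioxolanes, applied here to a quinol whose substituent is an acyloxymethyl group. The dioxolane closes in the 5-exo-trig mode, with oxygen attacking C6 and C6=C5 outside the new ring. C1 and C6 are set together by the catalyst, which has to distinguish the enantiotopic arms C6=C5 and C2=C3, and the cis ring fusion follows from the three-atom tether, which can reach C6 only on the face of C1–O. The acetal carbon is set by the substrate, since the hemiacetal enantiomer that places cyclohexyl on the convex face should cyclise, and this centre is removed in step 11 in any case. The step needs enantiotopic-group selectivity and a single addition; 4 has one hydroxyl only, its arms differ only in their relation to the catalyst, and the benzoate is not nucleophilic under these conditions. The reaction is stopped at full conversion, because the oxa-Michael step is reversible and long exposure to acid would erode the enantiomeric purity.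

Step 4
Reactants: 7 [(1S,6S)-1,6-[(R)-cyclohexylmethylidenedioxy]-4-oxocyclohex-2-en-1-yl]methyl benzoate
Product: 8 [4-(tert-butyldimethylsilyloxy)-1,6-(cyclohexylmethylidenedioxy)cyclohexa-2,4-dien-1-yl]methyl benzoate (C1, C6 and acetal carbon as in 7)
Conditions: TBSOTf, Et3N, CH2Cl2, −78 to 0 °C
Reagents that add atoms: tert-butyldimethylsilyl trifluoromethanesulfonate, CC(C)(C)[Si](C)(C)OS(=O)(=O)C(F)(F)F
Why: Soft enolisation with a silyl triflate and an amine; C1 is quaternary, so the silylated enone can lose a proton only from C5 and the cross-conjugated 2-silyloxy diene is the only possible enol ether. No metal enolate is formed, which should hold back β-elimination of the C6 oxygen (the reverse of step 3), and the excess amine shields the acetal from the silyl triflate.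

Step 5
Reactants: 8 [4-(tert-butyldimethylsilyloxy)-1,6-(cyclohexylmethylidenedioxy)cyclohexa-2,4-dien-1-yl]methyl benzoate
Product: 10 [5α-(tert-butyldimethylsilyloxy)-1,6-(cyclohexylmethylidenedioxy)-4-oxocyclohex-2-en-1-yl]methyl benzoate (C5–OSi trans to C6–O), via silyloxy epoxide 9 (not isolated)
Conditions: mCPBA, CH2Cl2, −20 to 0 °C
Reagents that add atoms: 3-chloroperoxybenzoic acid, O=C(OO)c1cccc(Cl)c1
Why: Rubottom oxidation; the peracid epoxidises the electron-rich C4=C5 enol ether bond and leaves the less nucleophilic C2=C3 bond alone, and the silyloxy epoxide 9 opens with 1,4-migration of silicon to give the O5-silylated α'-hydroxy enone. The oxidant should approach C5 on the α face, anti to the allylic C6–O bond and away from the dioxolane, which places C5–O trans to C6–O.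

Step 6
Reactants: 10 [5α-(tert-butyldimethylsilyloxy)-1,6-(cyclohexylmethylidenedioxy)-4-oxocyclohex-2-en-1-yl]methyl benzoate
Product: 11 [2α,3α-epoxy-5α-(tert-butyldimethylsilyloxy)-1,6-(cyclohexylmethylidenedioxy)-4-oxocyclohexyl]methyl benzoate
Conditions: t-BuOOH, DBU, CH2Cl2, 0 °C to rt
Reagents that add atoms: tert-butyl hydroperoxide, CC(C)(C)OO
Why: Weitz–Scheffer (nucleophilic) epoxidation of the enone; the hydroperoxide anion should add to C2 anti to the C1–O bond, on the face not covered by the dioxolane, and the enolate then closes on oxygen, so both epoxide C–O bonds lie on the α face. Aprotic conditions spare the C7 benzoate, and the silyl ether makes C5–H much less acidic than an acyloxy group would, which keeps retro-oxa-Michael opening at C6 slow.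

Step 7
Reactants: 11 [2α,3α-epoxy-5α-(tert-butyldimethylsilyloxy)-1,6-(cyclohexylmethylidenedioxy)-4-oxocyclohexyl]methyl benzoate
Product: 14 [2α-hydroxy-5α-(tert-butyldimethylsilyloxy)-1,6-(cyclohexylmethylidenedioxy)cyclohex-3-en-1-yl]methyl benzoate, via epoxy hydrazone 12 (not isolated), via vinyl diazene 13 (not isolated)
Conditions: N2H4·H2O, AcOH (cat.), MeOH, 0 °C to rt
Reagents that add atoms: none
Why: Wharton transposition; hydrazone 12 opens the epoxide to the vinyl diazene 13, which loses N2 and leaves hydrogen at C4, so the C2–O bond of the epoxide is kept with its α configuration and the double bond moves to C3=C4. A benzoyl shift from O7 to O2 or partial hydrazinolysis at O7 would be harmless, because step 8 acylates whichever of these hydroxyls is free.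

Step 8
Reactants: 14 [2α-hydroxy-5α-(tert-butyldimethylsilyloxy)-1,6-(cyclohexylmethylidenedioxy)cyclohex-3-en-1-yl]methyl benzoate; 15 benzoyl chloride
Product: 16 [2α-benzoyloxy-5α-(tert-butyldimethylsilyloxy)-1,6-(cyclohexylmethylidenedioxy)cyclohex-3-en-1-yl]methyl benzoate
Conditions: BzCl, pyridine, DMAP (cat.), CH2Cl2, 0 °C to rt
Reagents that add atoms: benzoyl chloride, O=C(Cl)c1ccccc1
Why: DMAP-catalysed acylation of the only free hydroxyl; the configuration at C2 is not touched.

Step 9
Reactants: 16 [2α-benzoyloxy-5α-(tert-butyldimethylsilyloxy)-1,6-(cyclohexylmethylidenedioxy)cyclohex-3-en-1-yl]methyl benzoate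
Product: 17 [2α-benzoyloxy-5α-hydroxy-1,6-(cyclohexylmethylidenedioxy)cyclohex-3-en-1-yl]methyl benzoate
Conditions: HF·pyridine, pyridine, THF, 0 °C to rt
Reagents that add atoms: none
Why: Fluoride cleavage of the silyl ether under buffered, non-basic conditions, so that the benzoates neither migrate nor are lost and the acetal is kept.

Step 10
Reactants: 17 [2α-benzoyloxy-5α-hydroxy-1,6-(cyclohexylmethylidenedioxy)cyclohex-3-en-1-yl]methyl benzoate; 2 benzoic acid
Product: 18 [2α,5β-bis(benzoyloxy)-1,6-(cyclohexylmethylidenedioxy)cyclohex-3-en-1-yl]methyl benzoate
Conditions: PPh3, DIAD, PhCO2H, toluene, 0 °C to rt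
Reagents that add atoms: benzoic acid, O=C(O)c1ccccc1
Why: Mitsunobu reaction of a secondary allylic alcohol; benzoate displaces the oxyphosphonium group at C5 by SN2 with inversion, which turns the α alcohol into the β benzoate cis to C6–O and completes the acylation pattern. Anti elimination towards C6 is not possible because H6 and the leaving group are cis.

Step 11
Reactants: 18 [2α,5β-bis(benzoyloxy)-1,6-(cyclohexylmethylidenedioxy)cyclohex-3-en-1-yl]methyl benzoate
Product: 19 [(1S,2S,5S,6S)-2,5-bis(benzoyloxy)-1,6-dihydroxycyclohex-3-en-1-yl]methyl benzoate
Conditions: TFA/H2O (9:1), CH2Cl2, 0 °C to rt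
Reagents that add atoms: none
Why: Acid hydrolysis of the aldehyde acetal releases O1–H, O6–H and cyclohexanecarbaldehyde; benzoates are stable to aqueous acid, and acid, unlike base, should not move acyl groups to the new hydroxyls at a useful rate, so the work-up is kept free of base.

## Compound list

1 | 4-hydroxybenzyl alcohol | OCc1ccc(O)cc1 | starting material
2 | benzoic acid | O=C(O)c1ccccc1 | starting material
3 | 4-hydroxybenzyl benzoate | O=C(OCc1ccc(O)cc1)c1ccccc1 | intermediate
4 | (1-hydroxy-4-oxocyclohexa-2,5-dien-1-yl)methyl benzoate (achiral para-quinol) | O=C(OCC1(O)C=CC(=O)C=C1)c1ccccc1 | intermediate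
5 | cyclohexanecarbaldehyde | O=CC1CCCCC1 | starting material
6 | hemiacetal of 4 with 5 at O1, [1-[cyclohexyl(hydroxy)methoxy]-4-oxocyclohexa-2,5-dien-1-yl]methyl benzoate (the enantiomer that cyclises is drawn; not isolated) | O=C(OCC1(O[C@H](C2CCCCC2)O)C=CC(=O)C=C1)c1ccccc1 | intermediate
7 | [(1S,6S)-1,6-[(R)-cyclohexylmethylidenedioxy]-4-oxocyclohex-2-en-1-yl]methyl benzoate (cis-fused dioxolane on the β face, cyclohexyl exo) | O=C(OC[C@@]1(O[C@H](C2CCCCC2)O3)C=CC(=O)C[C@@H]13)c1ccccc1 | intermediate
8 | tert-butyldimethylsilyl dienol ether of 7 (C2=C3 and C4(OSi)=C5) | O=C(OC[C@@]1(O[C@H](C2CCCCC2)O3)C=CC(O[Si](C)(C)C(C)(C)C)=C[C@@H]13)c1ccccc1 | intermediate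
9 | 4α,5α-epoxide of 8 (4-silyloxy oxirane; not isolated) | O=C(OC[C@@]1(O[C@H](C2CCCCC2)O3)C=C[C@@]4(O[Si](C)(C)C(C)(C)C)O[C@H]4[C@@H]13)c1ccccc1 | intermediate
10 | α'-silyloxy enone: C4 ketone, C2=C3, C5–OSi on the α face (trans to C6–O) | O=C(OC[C@@]1(O[C@H](C2CCCCC2)O3)C=CC(=O)[C@@H](O[Si](C)(C)C(C)(C)C)[C@@H]13)c1ccccc1 | intermediate
11 | 2α,3α-epoxy ketone derived from 10 | O=C(OC[C@@]1(O[C@H](C2CCCCC2)O3)[C@H]4O[C@H]4C(=O)[C@@H](O[Si](C)(C)C(C)(C)C)[C@@H]13)c1ccccc1 | intermediate
12 | C4 hydrazone of 11 (not isolated) | O=C(OC[C@@]1(O[C@H](C2CCCCC2)O3)[C@H]4O[C@H]4C(=NN)[C@@H](O[Si](C)(C)C(C)(C)C)[C@@H]13)c1ccccc1 | intermediate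
13 | vinyl diazene: C2–OH (α), C3=C4–N=NH (not isolated) | O=C(OC[C@@]1(O[C@H](C2CCCCC2)O3)[C@@H](O)C=C(N=N)[C@@H](O[Si](C)(C)C(C)(C)C)[C@@H]13)c1ccccc1 | intermediate
14 | allylic alcohol: C2–OH α, C3=C4, C5–OSi α, O1/O6 acetal, O7 benzoate | O=C(OC[C@@]1(O[C@H](C2CCCCC2)O3)[C@@H](O)C=C[C@@H](O[Si](C)(C)C(C)(C)C)[C@@H]13)c1ccccc1 | intermediate
15 | benzoyl chloride | O=C(Cl)c1ccccc1 | starting material
16 | O2-benzoate of 14 | O=C(OC[C@@]1(O[C@H](C2CCCCC2)O3)[C@@H](OC(=O)c4ccccc4)C=C[C@@H](O[Si](C)(C)C(C)(C)C)[C@@H]13)c1ccccc1 | intermediate
17 | C5 alcohol (α) obtained from 16 | O=C(OC[C@@]1(O[C@H](C2CCCCC2)O3)[C@@H](OC(=O)c4ccccc4)C=C[C@@H](O)[C@@H]13)c1ccccc1 | intermediate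
18 | 1,6-O-cyclohexylmethylidene acetal of 19 (C2–OBz α, C5–OBz β) | O=C(OC[C@@]1(O[C@H](C2CCCCC2)O3)[C@@H](OC(=O)c4ccccc4)C=C[C@H](OC(=O)c4ccccc4)[C@@H]13)c1ccccc1 | intermediate
19 | [(1S,2S,5S,6S)-2,5-bis(benzoyloxy)-1,6-dihydroxycyclohex-3-en-1-yl]methyl benzoate | O=C(OC[C@@]1(O)[C@@H](OC(=O)c2ccccc2)C=C[C@H](OC(=O)c2ccccc2)[C@@H]1O)c1ccccc1 | target

## Step count and risk

Total step count: 11. Longest linear sequence: 11 steps (1 to 19).

**Step 3 (key step).** The most likely failure is insufficient enantiotopic-arm selectivity or slow hemiacetal formation. The benzoyloxymethyl group lowers the nucleophilicity of the tertiary hydroxyl and gives the catalyst a second hydrogen-bond acceptor, and reversible ring opening can erode the selectivity. The fallback sets out from 4 and 5 and returns at 7. The cascade is run with achiral diphenyl phosphate, (PhO)2P(O)OH, which relies only on the enforced cis fusion and gives 7 together with its enantiomer, ent-dioxolane enone F1. The two are separated by preparative chromatography on a chiral stationary phase. F1 is returned to the same acid, where retro-oxa-Michael opening and hemiacetal exchange through the achiral quinol 4 regenerate the racemate for another pass.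

**Step 6.** The risk is poor facial selectivity at C2, because the α face carries the C7 benzoyloxymethyl group and the hydroperoxide may prefer the β face. The fallback sets out from 10 and returns at 14. The β-epoxy ketone F2 is taken through the same Wharton conditions to the C2-epimeric allylic alcohol F3. Oxidation with Dess–Martin periodinane gives the C2 enone F4, and Luche reduction (NaBH4, CeCl3·7H2O, MeOH, −78 °C) then delivers hydride to the same, more accessible β face and leaves C2–OH on the α face, which is 14. Whichever face of C2 is open, one of the two sequences gives the required configuration.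

**Step 10.** The risk is that the displacement at C5 is slowed by the adjacent cis C6–O bond and the concave face, letting SN2' attack at C3 or simple non-reaction compete. The fallback sets out from 17 and returns at 18. Dess–Martin oxidation gives the C5 enone F5, and Luche reduction brings hydride in on the convex α face to give the β alcohol F6, cis to C6–O. Benzoylation with 15 (pyridine, DMAP) gives 18. Because the oxidation erases the C5 configuration, this sequence also makes the route independent of the facial outcome of step 5.

**Step 4.** The risk is loss of the C6 oxygen by β-elimination during enolisation, or opening of the acetal by the silyl triflate. The fallback sets out from 7 and returns at 18; it introduces the C5 oxygen after the transposition instead of through an enol ether. Epoxidation of 7 (t-BuOOH, DBU) gives the epoxy ketone F7, Wharton transposition gives the allylic alcohol F8, and benzoylation with 15 gives the C2 benzoate F9. Allylic oxidation of the C5 methylene with CrO3·3,5-dimethylpyrazole gives the enone F5, which is reduced to F6 and benzoylated to 18 as described for step 10.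

**Step 7.** The risk is slow hydrazone formation at the hindered C4 ketone, with attack of hydrazine on the epoxide or on the ester taking over. The fallback sets out from 11 and returns at 14. Reduction (NaBH4, CeCl3·7H2O) gives the epoxy alcohol F10, whose C4 configuration is of no consequence. 1,1'-Thiocarbonyldiimidazole converts it into the imidazolylthiocarbonate F11. Bu3SnH with AIBN in toluene at 80 °C generates the C4 radical, which opens the epoxide; the oxygen radical at C2 takes hydrogen from the stannane to give 14. A high stannane concentration is used to outrun β-scission.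

## Further compounds

F1 | step 3 | enantiomer of 7, [(1R,6R)-1,6-[(S)-cyclohexylmethylidenedioxy]-4-oxocyclohex-2-en-1-yl]methyl benzoate | O=C(OC[C@]1(O[C@@H](C2CCCCC2)O3)C=CC(=O)C[C@H]13)c1ccccc1
F2 | step 6 | 2β,3β-epoxy ketone, epoxide epimer of 11 | O=C(OC[C@@]1(O[C@H](C2CCCCC2)O3)[C@@H]4O[C@@H]4C(=O)[C@@H](O[Si](C)(C)C(C)(C)C)[C@@H]13)c1ccccc1
F3 | step 6 | C2 epimer of 14 (C2–OH on the β face) | O=C(OC[C@@]1(O[C@H](C2CCCCC2)O3)[C@H](O)C=C[C@@H](O[Si](C)(C)C(C)(C)C)[C@@H]13)c1ccccc1
F4 | step 6 | C2 enone (C2=O, C3=C4, C5–OSi α) | O=C(OC[C@@]1(O[C@H](C2CCCCC2)O3)C(=O)C=C[C@@H](O[Si](C)(C)C(C)(C)C)[C@@H]13)c1ccccc1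
F5 | step 10 | C5 enone (C5=O, C3=C4, C2–OBz α) | O=C(OC[C@@]1(O[C@H](C2CCCCC2)O3)[C@@H](OC(=O)c4ccccc4)C=CC(=O)[C@@H]13)c1ccccc1
F6 | step 10 | C5 epimer of 17 (C5–OH on the β face) | O=C(OC[C@@]1(O[C@H](C2CCCCC2)O3)[C@@H](OC(=O)c4ccccc4)C=C[C@H](O)[C@@H]13)c1ccccc1
F7 | step 4 | 2α,3α-epoxy ketone from 7 (C5 methylene) | O=C(OC[C@@]1(O[C@H](C2CCCCC2)O3)[C@H]4O[C@H]4C(=O)C[C@@H]13)c1ccccc1
F8 | step 4 | allylic alcohol with C2–OH α, C3=C4 and C5 methylene | O=C(OC[C@@]1(O[C@H](C2CCCCC2)O3)[C@@H](O)C=CC[C@@H]13)c1ccccc1
F9 | step 4 | O2-benzoate of F8 | O=C(OC[C@@]1(O[C@H](C2CCCCC2)O3)[C@@H](OC(=O)c4ccccc4)C=CC[C@@H]13)c1ccccc1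
F10 | step 7 | epoxy alcohol from 11 (C4–OH, drawn α) | O=C(OC[C@@]1(O[C@H](C2CCCCC2)O3)[C@H]4O[C@H]4[C@@H](O)[C@@H](O[Si](C)(C)C(C)(C)C)[C@@H]13)c1ccccc1
F11 | step 7 | O4-(imidazol-1-ylthiocarbonyl) derivative of F10 | O=C(OC[C@@]1(O[C@H](C2CCCCC2)O3)[C@H]4O[C@H]4[C@@H](OC(=S)n5ccnc5)[C@@H](O[Si](C)(C)C(C)(C)C)[C@@H]13)c1ccccc1
A1 | alternative 1 | cyclohex-3-ene-1-carboxylic acid with C1–OMOM, C2–OPMB and C5,C6-acetonide | OC(=O)[C@@]1(OCOC)[C@@H](OCc3ccc(OC)cc3)C=C[C@H](OC(C)(C)O2)[C@@H]12
A2 | alternative 1 | D-galactose (open-chain form) | O=C[C@H](O)[C@@H](O)[C@@H](O)[C@H](O)CO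
A3 | alternative 2 | cyclohexenol with free C2–OH, C1,C6-acetonide and O5, O7 benzoates | O=C(OC[C@@]1(OC(C)(C)O2)[C@@H](O)C=C[C@H](OC(=O)c3ccccc3)[C@@H]12)c1ccccc1
A4 | alternative 2 | L-ribose (open-chain form) | O=C[C@@H](O)[C@@H](O)[C@@H](O)CO
A5 | alternative 3 | 2-bromo-7-oxabicyclo[2.2.1]hept-5-ene-2-carbaldehyde (exo-formyl) | O=C[C@]1(Br)[C@H]2C=C[C@H](O2)C1
A6 | alternative 3 | furan | c1ccoc1
A7 | alternative 3 | 2-bromoacrolein | C=C(Br)C=O
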